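## Retrosynthetic overview

1. The last disconnection is the 7‑O–Si bond. Before it, the C4–C4a bond of the 2,2‑dimethyl‑2H‑pyran (ring D) on ring B and the C3'–prenyl bond are both traced back to one bis‑ether, 16 (O2'–CMe2CH=CH2, O4'–CMe2C≡CH), by a one‑flask double Claisen cascade.
2. Enabling feature: ring B is a resorcinol whose two carbon substituents (prenyl at C3', pyran C4 at C5') each sit ortho to a phenolic oxygen. O2' has C3' as its only free ortho carbon because C1' carries the chroman, so the fast allyl shift fills C3' and leaves C5' as the only site for the slower propargyl shift from O4'.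
3. Bis‑ether 16 comes from the differentiated isoflavan 9 (2'‑OMOM, 4'‑OH, 7‑OTIPS) by copper‑catalysed propargylation, MOM removal and palladium‑catalysed O‑tert‑prenylation.
4. The isoflavan core comes from palladium‑catalysed α‑arylation of a 7‑silyloxychroman‑4‑one with a ring B bromide; a stereoconvergent transfer hydrogenation then sets C3 as R, and hydrogenolysis removes C4–OH and the benzyl group.
5. Ring order: rings A and C are purchased as the chromanone, ring B is attached, ring D is closed last.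

Key step: step 10

Remark: isoflavan locants are used (chroman O1–C8a, ring B C1'–C6'); the pyran fused to ring B is ring D with its own locants O1, C2, C3, C4, C4a; 5‑(benzyloxy)‑2‑bromophenol is taken as purchasable.

## Route

Step 1
Reactants: 1 7‑hydroxychroman‑4‑one; 2 chlorotriisopropylsilane (TIPSCl)
Product: 3 7‑[(triisopropylsilyl)oxy]chroman‑4‑one
Conditions: TIPSCl, imidazole, DMF, rt
Reagents that add atoms: chlorotriisopropylsilane (2), CC(C)[Si](Cl)(C(C)C)C(C)C
Why: Imidazole‑promoted silylation of the only phenol gives a bulky aryl silyl ether that should survive base, transfer hydrogenation, hydrogenolysis, dilute acid and heat and is removable by fluoride at the end.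

Step 2
Reactants: 4 5‑(benzyloxy)‑2‑bromophenol; 5 chloromethyl methyl ether (MOMCl)
Product: 6 4‑(benzyloxy)‑1‑bromo‑2‑(methoxymethoxy)benzene
Conditions: MOMCl, iPr2NEt, CH2Cl2, 0 °C to rt
Reagents that add atoms: chloromethyl methyl ether (5), COCCl
Why: O‑Alkylation of the phenol (Williamson‑type acetal formation) masks the future 2'‑OH with a group that withstands arylation and hydrogenolysis and differs from the benzyl group on the future 4'‑O.

Step 3
Reactants: 3 7‑[(triisopropylsilyl)oxy]chroman‑4‑one; 6 4‑(benzyloxy)‑1‑bromo‑2‑(methoxymethoxy)benzene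
Product: 7 rac‑3‑[4‑(benzyloxy)‑2‑(methoxymethoxy)phenyl]‑7‑[(triisopropylsilyl)oxy]chroman‑4‑one
Conditions: Pd2(dba)3 (cat.), t‑Bu3P·HBF4 (cat.), NaOtBu, toluene, 60 °C, 3 in slight excess
Reagents that add atoms: none
Why: Palladium‑catalysed ketone α‑arylation (oxidative addition of zerovalent palladium into C–Br, enolate binding, reductive elimination) forms the C3–C1' bond as known for chroman‑4‑ones; the C3 centre is formed racemic, which is acceptable because step 4 is stereoconvergent.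

Step 4
Reactants: 7 rac‑3‑[4‑(benzyloxy)‑2‑(methoxymethoxy)phenyl]‑7‑[(triisopropylsilyl)oxy]chroman‑4‑one
Product: 8 (3R,4R)‑3‑[4‑(benzyloxy)‑2‑(methoxymethoxy)phenyl]‑7‑[(triisopropylsilyl)oxy]chroman‑4‑ol (cis)
Conditions: RuCl[(R,R)‑TsDPEN](p‑cymene) (cat.), HCO2H–Et3N (5:2), EtOAc, 40 °C
Reagents that add atoms: none
Why: Noyori asymmetric transfer hydrogenation with dynamic kinetic resolution: C3 epimerises through the enol faster than reduction, the (R,R) catalyst should fix C4 as R by hydride delivery to one carbonyl face (CH–π contact with ring A) and reduce the enantiomer in which hydride enters anti to the 3‑aryl group, so both enantiomers of 7 should converge on the cis (3R,4R) alcohol.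

Step 5
Reactants: 8 (3R,4R)‑3‑[4‑(benzyloxy)‑2‑(methoxymethoxy)phenyl]‑7‑[(triisopropylsilyl)oxy]chroman‑4‑ol
Product: 9 4‑[(3R)‑7‑[(triisopropylsilyl)oxy]chroman‑3‑yl]‑3‑(methoxymethoxy)phenol
Conditions: H2 (1 atm), 10% Pd/C, EtOH–EtOAc, AcOH (cat.), rt
Reagents that add atoms: none
Why: Catalytic hydrogenolysis should cleave both the benzyl ether and the benzylic C4–OH bond (activated by O1 and the para 7‑oxygen) while the silyl ether and MOM acetal remain; C3 is not involved, so the R centre from step 4 is kept.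

Step 6
Reactants: 9 4‑[(3R)‑7‑[(triisopropylsilyl)oxy]chroman‑3‑yl]‑3‑(methoxymethoxy)phenol; 10 3‑chloro‑3‑methylbut‑1‑yne
Product: 11 triisopropyl{[(3R)‑3‑[2‑(methoxymethoxy)‑4‑[(2‑methylbut‑3‑yn‑2‑yl)oxy]phenyl]chroman‑7‑yl]oxy}silane
Conditions: 10, CuCl2·2H2O (cat.), DBU, MeCN, 0 °C
Reagents that add atoms: 3‑chloro‑3‑methylbut‑1‑yne (10), CC(C)(Cl)C#C
Why: Copper‑catalysed propargylic substitution (a copper acetylide‑derived electrophile captured by the phenoxide) is the standard way to make tertiary aryl propargyl ethers, and 4'‑OH is the only free phenol.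

Step 7
Reactants: 11 triisopropyl{[(3R)‑3‑[2‑(methoxymethoxy)‑4‑[(2‑methylbut‑3‑yn‑2‑yl)oxy]phenyl]chroman‑7‑yl]oxy}silane
Product: 12 2‑[(3R)‑7‑[(triisopropylsilyl)oxy]chroman‑3‑yl]‑5‑[(2‑methylbut‑3‑yn‑2‑yl)oxy]phenol
Conditions: HCl (0.5 M) in MeOH–THF, 40 °C
Reagents that add atoms: none
Why: Acid‑catalysed acetal exchange with methanol should free 2'‑OH, since the tertiary propargylic ether ionises far more slowly than an acetal and the aryl TIPS ether tolerates dilute acid; the step is placed before any acid‑sensitive allyl ether, prenylphenol or chromene exists.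

Step 8
Reactants: 13 2‑methylbut‑3‑en‑2‑ol; 14 methyl chloroformate
Product: 15 methyl 2‑methylbut‑3‑en‑2‑yl carbonate
Conditions: n‑BuLi, THF, −78 °C; then ClCO2Me, −78 to 0 °C
Reagents that add atoms: methyl chloroformate (14), COC(=O)Cl
Why: Acylation of the lithium alkoxide with a chloroformate gives the tertiary allylic carbonate that serves as π‑allyl precursor in step 9.

Step 9
Reactants: 12 2‑[(3R)‑7‑[(triisopropylsilyl)oxy]chroman‑3‑yl]‑5‑[(2‑methylbut‑3‑yn‑2‑yl)oxy]phenol; 15 methyl 2‑methylbut‑3‑en‑2‑yl carbonate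
Product: 16 triisopropyl{[(3R)‑3‑[2‑[(2‑methylbut‑3‑en‑2‑yl)oxy]‑4‑[(2‑methylbut‑3‑yn‑2‑yl)oxy]phenyl]chroman‑7‑yl]oxy}silane
Conditions: 15 (excess), Pd(PPh3)4 (cat.), 4 Å MS, THF, 0 °C, short reaction time
Reagents that add atoms: methyl 2‑methylbut‑3‑en‑2‑yl carbonate (15), COC(=O)OC(C)(C)C=C
Why: Tsuji–Trost O‑allylation: zerovalent palladium ionises the carbonate to a 1,1‑dimethyl‑π‑allyl complex plus methoxide, and the phenoxide should attack the more substituted terminus under kinetic control to give the tertiary (reverse‑prenyl) aryl ether, as known for phenols with this carbonate class.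

Step 10
Reactants: 16 triisopropyl{[(3R)‑3‑[2‑[(2‑methylbut‑3‑en‑2‑yl)oxy]‑4‑[(2‑methylbut‑3‑yn‑2‑yl)oxy]phenyl]chroman‑7‑yl]oxy}silane
Product: 19 6‑[(3R)‑7‑[(triisopropylsilyl)oxy]chroman‑3‑yl]‑2,2‑dimethyl‑8‑(3‑methylbut‑2‑en‑1‑yl)‑2H‑chromen‑7‑ol, via prenylphenol propargyl ether 17 (not isolated), via ortho‑allenylphenol 18 (not isolated)
Conditions: PhNEt2 (degassed), Ar, 110 °C; then 180 °C
Reagents that add atoms: none
Why: Two aromatic Claisen rearrangements run in sequence in one flask: at 110 °C the 1,1‑dimethylallyl ether on O2' undergoes a [3,3] shift to C3' and tautomerises to the 3'‑prenyl‑2'‑phenol 17, and at 180 °C the propargyl ether on O4' undergoes a propargyl Claisen [3,3] shift that joins the alkyne terminus to C5', followed by enolisation to allenylphenol 18, a [1,5]‑hydrogen shift to an ortho‑quinone methide and oxa‑6π electrocyclisation. The closest known reaction types are the thermal conversion of aryl 1,1‑dimethylpropargyl ethers into 2,2‑dimethyl‑2H‑chromenes and the Claisen rearrangement of aryl 1,1‑dimethylallyl ethers to ortho‑prenylphenols. Ring D is thus closed net across the new C4–C4a bond: the σ‑bond is made in the [3,3] step through a six‑membered cyclic transition state and the ring is completed by a thermal disrotatory 6π closure that restores the O–CMe2 bond. No stereocenter is formed, and C3 of the chroman is remote from every bond change and should not epimerise under neutral thermal conditions. The step needs the alkyne shift to go to C5' and not to C3'; this is secured by the large rate difference between the two rearrangements, so that the prenyl group occupies C3' before the propargyl ether reacts and C5' is then its only free ortho position. The basic solvent should suppress acid‑catalysed addition of the new 2'‑OH to the prenyl double bond.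

Step 11
Reactants: 19 6‑[(3R)‑7‑[(triisopropylsilyl)oxy]chroman‑3‑yl]‑2,2‑dimethyl‑8‑(3‑methylbut‑2‑en‑1‑yl)‑2H‑chromen‑7‑ol
Product: 20 6‑[(3R)‑7‑hydroxychroman‑3‑yl]‑2,2‑dimethyl‑8‑(3‑methylbut‑2‑en‑1‑yl)‑2H‑chromen‑7‑ol (target)
Conditions: TBAF, AcOH, THF, 0 °C
Reagents that add atoms: none
Why: Fluoride‑driven cleavage of the aryl silyl ether, buffered with acetic acid, should free 7‑OH without affecting the chromene, the prenyl group or the C3 centre.

## Compound list

1 | 7‑hydroxychroman‑4‑one | O=C1CCOc2cc(O)ccc21 | starting material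
2 | chlorotriisopropylsilane | CC(C)[Si](Cl)(C(C)C)C(C)C | starting material
3 | 7‑[(triisopropylsilyl)oxy]chroman‑4‑one | O=C1CCOc2cc(O[Si](C(C)C)(C(C)C)C(C)C)ccc21 | intermediate
4 | 5‑(benzyloxy)‑2‑bromophenol | Oc1cc(OCc2ccccc2)ccc1Br | starting material
5 | chloromethyl methyl ether | COCCl | starting material
6 | 4‑(benzyloxy)‑1‑bromo‑2‑(methoxymethoxy)benzene | COCOc1cc(OCc2ccccc2)ccc1Br | intermediate
7 | rac‑3‑[4‑(benzyloxy)‑2‑(methoxymethoxy)phenyl]‑7‑[(triisopropylsilyl)oxy]chroman‑4‑one | COCOc1cc(OCc2ccccc2)ccc1C1COc2cc(O[Si](C(C)C)(C(C)C)C(C)C)ccc2C1=O | intermediate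
8 | (3R,4R)‑3‑[4‑(benzyloxy)‑2‑(methoxymethoxy)phenyl]‑7‑[(triisopropylsilyl)oxy]chroman‑4‑ol | COCOc1cc(OCc2ccccc2)ccc1[C@@H]1COc2cc(O[Si](C(C)C)(C(C)C)C(C)C)ccc2[C@@H]1O | intermediate
9 | 4‑[(3R)‑7‑[(triisopropylsilyl)oxy]chroman‑3‑yl]‑3‑(methoxymethoxy)phenol | COCOc1cc(O)ccc1[C@@H]1COc2cc(O[Si](C(C)C)(C(C)C)C(C)C)ccc2C1 | intermediate
10 | 3‑chloro‑3‑methylbut‑1‑yne | CC(C)(Cl)C#C | starting material
11 | triisopropyl{[(3R)‑3‑[2‑(methoxymethoxy)‑4‑[(2‑methylbut‑3‑yn‑2‑yl)oxy]phenyl]chroman‑7‑yl]oxy}silane | COCOc1cc(OC(C)(C)C#C)ccc1[C@@H]1COc2cc(O[Si](C(C)C)(C(C)C)C(C)C)ccc2C1 | intermediate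
12 | 2‑[(3R)‑7‑[(triisopropylsilyl)oxy]chroman‑3‑yl]‑5‑[(2‑methylbut‑3‑yn‑2‑yl)oxy]phenol | Oc1cc(OC(C)(C)C#C)ccc1[C@@H]1COc2cc(O[Si](C(C)C)(C(C)C)C(C)C)ccc2C1 | intermediate
13 | 2‑methylbut‑3‑en‑2‑ol | CC(C)(O)C=C | starting material
14 | methyl chloroformate | COC(=O)Cl | starting material
15 | methyl 2‑methylbut‑3‑en‑2‑yl carbonate | COC(=O)OC(C)(C)C=C | intermediate
16 | triisopropyl{[(3R)‑3‑[2‑[(2‑methylbut‑3‑en‑2‑yl)oxy]‑4‑[(2‑methylbut‑3‑yn‑2‑yl)oxy]phenyl]chroman‑7‑yl]oxy}silane | C=CC(C)(C)Oc1cc(OC(C)(C)C#C)ccc1[C@@H]1COc2cc(O[Si](C(C)C)(C(C)C)C(C)C)ccc2C1 | intermediate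
17 | 6‑[(3R)‑7‑[(triisopropylsilyl)oxy]chroman‑3‑yl]‑2‑(3‑methylbut‑2‑en‑1‑yl)‑3‑[(2‑methylbut‑3‑yn‑2‑yl)oxy]phenol | CC(C)=CCc1c(O)c([C@@H]2COc3cc(O[Si](C(C)C)(C(C)C)C(C)C)ccc3C2)ccc1OC(C)(C)C#C | intermediate
18 | 4‑[(3R)‑7‑[(triisopropylsilyl)oxy]chroman‑3‑yl]‑6‑(3‑methylbuta‑1,2‑dien‑1‑yl)‑2‑(3‑methylbut‑2‑en‑1‑yl)benzene‑1,3‑diol | CC(C)=CCc1c(O)c([C@@H]2COc3cc(O[Si](C(C)C)(C(C)C)C(C)C)ccc3C2)cc(C=C=C(C)C)c1O | intermediate
19 | 6‑[(3R)‑7‑[(triisopropylsilyl)oxy]chroman‑3‑yl]‑2,2‑dimethyl‑8‑(3‑methylbut‑2‑en‑1‑yl)‑2H‑chromen‑7‑ol | CC(C)=CCc1c(O)c([C@@H]2COc3cc(O[Si](C(C)C)(C(C)C)C(C)C)ccc3C2)cc2c1OC(C)(C)C=C2 | intermediate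
20 | 6‑[(3R)‑7‑hydroxychroman‑3‑yl]‑2,2‑dimethyl‑8‑(3‑methylbut‑2‑en‑1‑yl)‑2H‑chromen‑7‑ol (CNP0331403.1) | CC(C)=CCc1c(O)c([C@@H]2COc3cc(O)ccc3C2)cc2c1OC(C)(C)C=C2 | target

## Step count and risks

Total step count: 11 (including the preparation of reagent 15 and the two fragment protections).
Longest linear sequence: 9 steps (1, 3, 4, 5, 6, 7, 9, 10, 11) from 7‑hydroxychroman‑4‑one.

Steps most likely to fail:

1. Step 10. The propargyl shift may start before the allyl shift is complete, which would lose regiocontrol and give the angular pyran through C3'. The tertiary allyl ether may also fragment with loss of isoprene, or the propargyl group may shift onto the substituted C3' and be trapped by intramolecular cycloaddition. The fallback sets out from 16 and comes back at 19. Thermolysis is stopped after the 110 °C stage and 17 is isolated. Acetylation (Ac2O, pyridine, DMAP, CH2Cl2) should give 6‑[(3R)‑7‑[(triisopropylsilyl)oxy]chroman‑3‑yl]‑2‑(3‑methylbut‑2‑en‑1‑yl)‑3‑[(2‑methylbut‑3‑yn‑2‑yl)oxy]phenyl acetate F1. Ph3PAuNTf2 (cat.) in CH2Cl2 at rt should then close ring D by 6‑endo‑dig hydroarylation (monovalent gold activates the alkyne, C5' attacks, protodeauration), giving 6‑[(3R)‑7‑[(triisopropylsilyl)oxy]chroman‑3‑yl]‑2,2‑dimethyl‑8‑(3‑methylbut‑2‑en‑1‑yl)‑2H‑chromen‑7‑yl acetate F2. Hydrazine hydrate in THF should cleave the aryl acetate and return 19. The acetate keeps the phenol from adding to the prenyl group under the π‑acid.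

2. Step 9. The phenoxide may attack the unsubstituted allyl terminus (linear prenyl ether), the π‑allyl complex may lose a β‑hydrogen to give isoprene, or the terminal alkyne may engage the palladium catalyst. The fallback sets out from 9 and comes back at 17, which is then heated at 180 °C as in the second stage of step 10. MOMCl and iPr2NEt should give {[(3R)‑3‑[2,4‑bis(methoxymethoxy)phenyl]chroman‑7‑yl]oxy}triisopropylsilane F3. Directed ortho‑lithiation at C3' between the two acetal oxygens (n‑BuLi, THF, 0 °C), then CuI and prenyl bromide, should give {[(3R)‑3‑[2,4‑bis(methoxymethoxy)‑3‑(3‑methylbut‑2‑en‑1‑yl)phenyl]chroman‑7‑yl]oxy}triisopropylsilane F4. Dilute HCl in MeOH at rt should give 4‑[(3R)‑7‑[(triisopropylsilyl)oxy]chroman‑3‑yl]‑2‑(3‑methylbut‑2‑en‑1‑yl)benzene‑1,3‑diol F5. Copper‑catalysed propargylation as in step 6 should then take place at the less hindered 4'‑OH, because 2'‑OH is flanked by the chroman and the prenyl group, and give 17.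

3. Step 3. The chromanone enolate may open by retro‑oxa‑Michael reaction, a second arylation may occur at C3, or the base may attack the silyl ether. The fallback sets out from 3 and 6 and comes back at 8. Miyaura borylation of 6 (B2pin2, PdCl2(dppf), KOAc, dioxane, 80 °C) should give 2‑[4‑(benzyloxy)‑2‑(methoxymethoxy)phenyl]‑4,4,5,5‑tetramethyl‑1,3,2‑dioxaborolane F6. Dibromination of 3 with pyridinium tribromide should give 3,3‑dibromo‑7‑[(triisopropylsilyl)oxy]chroman‑4‑one F7, and Et3N should eliminate HBr to give 3‑bromo‑7‑[(triisopropylsilyl)oxy]‑4H‑chromen‑4‑one F8. Suzuki–Miyaura coupling of F6 and F8 (Pd(PPh3)4, K3PO4, toluene, 80 °C) should give the isoflavone 3‑[4‑(benzyloxy)‑2‑(methoxymethoxy)phenyl]‑7‑[(triisopropylsilyl)oxy]‑4H‑chromen‑4‑one F9. Transfer hydrogenation with RuCl[(R,R)‑TsDPEN](p‑cymene) and HCO2H–Et3N should then reduce the C2–C3 double bond and the ketone under dynamic kinetic resolution to give 8.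

Further compounds
F1 | step 10 | 6‑[(3R)‑7‑[(triisopropylsilyl)oxy]chroman‑3‑yl]‑2‑(3‑methylbut‑2‑en‑1‑yl)‑3‑[(2‑methylbut‑3‑yn‑2‑yl)oxy]phenyl acetate | CC(C)=CCc1c(OC(C)=O)c([C@@H]2COc3cc(O[Si](C(C)C)(C(C)C)C(C)C)ccc3C2)ccc1OC(C)(C)C#C
F2 | step 10 | 6‑[(3R)‑7‑[(triisopropylsilyl)oxy]chroman‑3‑yl]‑2,2‑dimethyl‑8‑(3‑methylbut‑2‑en‑1‑yl)‑2H‑chromen‑7‑yl acetate | CC(C)=CCc1c(OC(C)=O)c([C@@H]2COc3cc(O[Si](C(C)C)(C(C)C)C(C)C)ccc3C2)cc2c1OC(C)(C)C=C2
F3 | step 9 | {[(3R)‑3‑[2,4‑bis(methoxymethoxy)phenyl]chroman‑7‑yl]oxy}triisopropylsilane | COCOc1cc(OCOC)ccc1[C@@H]1COc2cc(O[Si](C(C)C)(C(C)C)C(C)C)ccc2C1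
F4 | step 9 | {[(3R)‑3‑[2,4‑bis(methoxymethoxy)‑3‑(3‑methylbut‑2‑en‑1‑yl)phenyl]chroman‑7‑yl]oxy}triisopropylsilane | COCOc1c(CC=C(C)C)c(OCOC)ccc1[C@@H]1COc2cc(O[Si](C(C)C)(C(C)C)C(C)C)ccc2C1
F5 | step 9 | 4‑[(3R)‑7‑[(triisopropylsilyl)oxy]chroman‑3‑yl]‑2‑(3‑methylbut‑2‑en‑1‑yl)benzene‑1,3‑diol | Oc1c(CC=C(C)C)c(O)ccc1[C@@H]1COc2cc(O[Si](C(C)C)(C(C)C)C(C)C)ccc2C1
F6 | step 3 | 2‑[4‑(benzyloxy)‑2‑(methoxymethoxy)phenyl]‑4,4,5,5‑tetramethyl‑1,3,2‑dioxaborolane | COCOc1cc(OCc2ccccc2)ccc1B1OC(C)(C)C(C)(C)O1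
F7 | step 3 | 3,3‑dibromo‑7‑[(triisopropylsilyl)oxy]chroman‑4‑one | O=C1c2ccc(O[Si](C(C)C)(C(C)C)C(C)C)cc2OCC1(Br)Br
F8 | step 3 | 3‑bromo‑7‑[(triisopropylsilyl)oxy]‑4H‑chromen‑4‑one | O=c1c(Br)coc2cc(O[Si](C(C)C)(C(C)C)C(C)C)ccc12
F9 | step 3 | 3‑[4‑(benzyloxy)‑2‑(methoxymethoxy)phenyl]‑7‑[(triisopropylsilyl)oxy]‑4H‑chromen‑4‑one | COCOc1cc(OCc2ccccc2)ccc1-c1coc2cc(O[Si](C(C)C)(C(C)C)C(C)C)ccc2c1=O
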